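## Retrosynthetic overview
1. Stolonic acid B ⇒ its methyl ester. Ring B (the 1,2-dioxane, formed last) opens at O–C3 by a retro peroxy-Michael step to a (6S)-hydroperoxide carrying an (E)-enoate.
2. C6 hydroperoxide ⇒ (6R)-alcohol, via the triflate and SN2 inversion with a masked hydroperoxide. C1–C2 ⇒ Wittig reaction on a C3 aldehyde obtained by hydroboration of a terminal alkene.
3. (19Z,21Z)-diene ⇒ Sonogashira coupling at C20–C21 of a C19 alkyne with (Z)-1-iodohex-1-ene, then Z-selective reduction, finished before any peroxide is present.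
4. Key C5–C6 bond ⇒ reagent-controlled asymmetric allylboration of a trans-THF carbaldehyde (C6–C19) with an allyl unit (C3–C5).
5. Ring A (the THF, formed first) ⇒ cobalt-catalysed aerobic oxidative cyclisation of an (R)-bishomoallylic alcohol made from undec-10-en-1-ol (epoxidation, hydrolytic kinetic resolution, allyl Grignard).

Assumption: positions are numbered along the fatty-acid chain (C1 = CO2H, C26 = CH3). Compound 8, Co(modp)2 and the cobalt salen complex are bought.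

## Route

Step 1
Reactants: 1 undec-10-en-1-ol
Product: 2 1-methoxy-4-[(undec-10-en-1-yloxy)methyl]benzene
Conditions: NaH, 4-methoxybenzyl chloride, Bu4NI (cat.), THF/DMF, 0 °C → rt
Reagents that add atoms: 4-methoxybenzyl chloride COc1ccc(CCl)cc1
Why: Williamson etherification of the primary alkoxide masks the C19 hydroxyl as a PMB ether that survives every step up to its oxidative removal in step 9.

Step 2
Reactants: 2 1-methoxy-4-[(undec-10-en-1-yloxy)methyl]benzene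
Product: 3 rac-2-{9-[(4-methoxybenzyl)oxy]nonyl}oxirane
Conditions: mCPBA, CH2Cl2, 0 °C → rt
Reagents that add atoms: mCPBA O=C(OO)c1cccc(Cl)c1
Why: Prilezhaev epoxidation of the only alkene gives the racemic terminal epoxide that feeds the resolution.

Step 3
Reactants: 3 rac-2-{9-[(4-methoxybenzyl)oxy]nonyl}oxirane
Product: 4 (2R)-2-{9-[(4-methoxybenzyl)oxy]nonyl}oxirane
Conditions: (R,R)-Co(salen) (0.5 mol %; salen = N,N'-bis(3,5-di-tert-butylsalicylidene)cyclohexane-1,2-diaminate), AcOH, air → (R,R)-Co(salen)(OAc); H2O (0.55 equiv), THF, 0 °C → rt; chromatography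
Reagents that add atoms: none
Why: In the Jacobsen hydrolytic kinetic resolution the (R,R)-catalyst hydrolyses the (S)-epoxide much faster, so unreacted (R)-4 (at most 50 %, ≥99 % ee) is recovered and fixes C10.

Step 4
Reactants: 4 (2R)-2-{9-[(4-methoxybenzyl)oxy]nonyl}oxirane
Product: 5 (5R)-14-[(4-methoxybenzyl)oxy]tetradec-1-en-5-ol
Conditions: allylMgBr, CuI (10 mol %), THF, −40 → 0 °C; then H2O
Reagents that add atoms: allylmagnesium bromide C=CC[Mg]Br
Why: Copper-catalysed SN2 opening of the epoxide at its unsubstituted carbon adds C6–C8 and leaves the C10–oxygen bond, hence the (R) configuration, untouched.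

Step 5
Reactants: 5 (5R)-14-[(4-methoxybenzyl)oxy]tetradec-1-en-5-ol
Product: 6 [(2S,5R)-5-{9-[(4-methoxybenzyl)oxy]nonyl}oxolan-2-yl]methanol
Conditions: Co(modp)2 (10 mol %; modp = 1-morpholinocarbamoyl-4,4-dimethylpentane-1,3-dionate), tBuOOH (10 mol %), O2 (1 atm), iPrOH, 55 °C
Reagents that add atoms: dioxygen O=O
Why: The Mukaiyama aerobic oxidative cyclisation of a bishomoallylic alcohol closes ring A in the 5-exo sense and gives the 2,5-trans tetrahydrofuran almost exclusively, so C10 (R) dictates C7 (S).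

Step 6
Reactants: 6 [(2S,5R)-5-{9-[(4-methoxybenzyl)oxy]nonyl}oxolan-2-yl]methanol
Product: 7 (2S,5R)-5-{9-[(4-methoxybenzyl)oxy]nonyl}oxolane-2-carbaldehyde
Conditions: Dess–Martin periodinane, CH2Cl2, 0 °C → rt; used crude at once
Reagents that add atoms: none
Why: Dess–Martin oxidation is non-basic and stops at the aldehyde, so the epimerisable C7 centre next to the formyl group is preserved.

Step 7 (key step)
Reactants: 7 (2S,5R)-5-{9-[(4-methoxybenzyl)oxy]nonyl}oxolane-2-carbaldehyde; 8 (+)-B-allyldiisopinocampheylborane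
Product: 10 (1R)-1-[(2S,5R)-5-{9-[(4-methoxybenzyl)oxy]nonyl}oxolan-2-yl]but-3-en-1-ol, via diisopinocampheylborinate ester 9 (not isolated)
Conditions: 8 (1 mol/L in pentane, 1.3 equiv), Et2O, −78 °C, 3 h; then aq NaOH (3 mol/L), 30 % H2O2, 0 °C → rt
Reagents that add atoms: none
Why: Brown asymmetric allylboration (carbonyl allylation) through a chair Zimmerman–Traxler transition state joins the C6–C19 aldehyde to the C3–C5 allyl unit, and the (−)-α-pinene-derived reagent attacks the Re face, which is also the Felkin–Anh/Cornforth face of the α-alkoxy aldehyde (matched pair), giving the (6R), 6,7-anti alcohol.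

Step 8
Reactants: 10 (1R)-1-[(2S,5R)-5-{9-[(4-methoxybenzyl)oxy]nonyl}oxolan-2-yl]but-3-en-1-ol
Product: 11 tert-butyl({(1R)-1-[(2S,5R)-5-{9-[(4-methoxybenzyl)oxy]nonyl}oxolan-2-yl]but-3-en-1-yl}oxy)dimethylsilane
Conditions: TBSOTf, 2,6-lutidine, CH2Cl2, 0 °C
Reagents that add atoms: tert-butyldimethylsilyl triflate CC(C)(C)[Si](C)(C)OS(=O)(=O)C(F)(F)F
Why: Silylation of the hindered secondary alcohol with the silyl triflate gives a TBS ether orthogonal to the PMB ether and leaves C6 unchanged.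

Step 9
Reactants: 11 tert-butyl({(1R)-1-[(2S,5R)-5-{9-[(4-methoxybenzyl)oxy]nonyl}oxolan-2-yl]but-3-en-1-yl}oxy)dimethylsilane
Product: 12 9-[(2R,5S)-5-{(1R)-1-[(tert-butyldimethylsilyl)oxy]but-3-en-1-yl}oxolan-2-yl]nonan-1-ol
Conditions: DDQ, CH2Cl2/pH 7 buffer, 0 °C
Reagents that add atoms: none
Why: Oxidative PMB cleavage by hydride abstraction at the electron-rich benzylic position frees only the C19 hydroxyl, and it is done before the diene exists.

Step 10
Reactants: 12 9-[(2R,5S)-5-{(1R)-1-[(tert-butyldimethylsilyl)oxy]but-3-en-1-yl}oxolan-2-yl]nonan-1-ol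
Product: 13 9-[(2R,5S)-5-{(1R)-1-[(tert-butyldimethylsilyl)oxy]but-3-en-1-yl}oxolan-2-yl]nonanal
Conditions: Dess–Martin periodinane, CH2Cl2, rt
Reagents that add atoms: none
Why: Dess–Martin oxidation takes the primary alcohol cleanly to the C19 aldehyde without touching the alkene or the silyl ether.

Step 11
Reactants: 13 9-[(2R,5S)-5-{(1R)-1-[(tert-butyldimethylsilyl)oxy]but-3-en-1-yl}oxolan-2-yl]nonanal
Product: 14 tert-butyl({(1R)-1-[(2S,5R)-5-(dec-9-yn-1-yl)oxolan-2-yl]but-3-en-1-yl}oxy)dimethylsilane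
Conditions: dimethyl (1-diazo-2-oxopropyl)phosphonate, K2CO3, MeOH, 0 °C → rt
Reagents that add atoms: dimethyl (1-diazo-2-oxopropyl)phosphonate COP(=O)(OC)C(=[N+]=[N-])C(C)=O
Why: Seyferth–Gilbert homologation in the Ohira–Bestmann variant adds C20 and converts the unbranched aldehyde into the terminal alkyne under mild carbonate conditions that a secondary TBS ether tolerates.

Step 12
Reactants: 15 hex-1-yne
Product: 16 1-iodohex-1-yne
Conditions: NIS, AgNO3 (10 mol %), acetone, rt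
Reagents that add atoms: N-iodosuccinimide O=C1CCC(=O)N1I
Why: Silver-catalysed electrophilic iodination of the terminal alkyne gives the 1-iodoalkyne in high yield.

Step 13
Reactants: 16 1-iodohex-1-yne
Product: 17 (1Z)-1-iodohex-1-ene
Conditions: 2-nitrobenzenesulfonohydrazide, Et3N, THF/iPrOH, rt, dark
Reagents that add atoms: none
Why: Diimide reduction delivers both hydrogens to the same face of the triple bond, so the vinyl iodide is formed with ≥98 % Z geometry (C21=C22).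

Step 14
Reactants: 14 tert-butyl({(1R)-1-[(2S,5R)-5-(dec-9-yn-1-yl)oxolan-2-yl]but-3-en-1-yl}oxy)dimethylsilane; 17 (1Z)-1-iodohex-1-ene
Product: 18 tert-butyl({(1R)-1-{(2S,5R)-5-[(11Z)-hexadec-11-en-9-yn-1-yl]oxolan-2-yl}but-3-en-1-yl}oxy)dimethylsilane
Conditions: Pd(PPh3)4 (5 mol %), CuI (10 mol %), Et3N, THF, rt
Reagents that add atoms: none
Why: Sonogashira coupling forms the C20–C21 bond at room temperature with full retention of the Z vinyl geometry, and the isolated terminal alkene is a spectator.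

Step 15
Reactants: 18 tert-butyl({(1R)-1-{(2S,5R)-5-[(11Z)-hexadec-11-en-9-yn-1-yl]oxolan-2-yl}but-3-en-1-yl}oxy)dimethylsilane
Product: 19 tert-butyl({(1R)-1-{(2S,5R)-5-[(9Z,11Z)-hexadeca-9,11-dien-1-yl]oxolan-2-yl}but-3-en-1-yl}oxy)dimethylsilane
Conditions: Zn dust activated by Cu(OAc)2 then AgNO3, MeOH/H2O/THF, 40 °C, dark
Reagents that add atoms: none
Why: The Boland reduction transfers two hydrogens cis to a conjugated triple bond only and does not over-reduce, giving the C19=C20 Z alkene and thus the Z,Z-diene.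

Step 16
Reactants: 19 tert-butyl({(1R)-1-{(2S,5R)-5-[(9Z,11Z)-hexadeca-9,11-dien-1-yl]oxolan-2-yl}but-3-en-1-yl}oxy)dimethylsilane
Product: 21 (4R)-4-[(tert-butyldimethylsilyl)oxy]-4-{(2S,5R)-5-[(9Z,11Z)-hexadeca-9,11-dien-1-yl]oxolan-2-yl}butan-1-ol, via B-alkyl-9-BBN adduct 20 (not isolated)
Conditions: 9-BBN (1.3 equiv), THF, 0 °C → rt; then aq NaOH (3 mol/L), 30 % H2O2, 0 °C
Reagents that add atoms: hydrogen peroxide OO
Why: Brown hydroboration–oxidation with 9-BBN is anti-Markovnikov and reacts with a monosubstituted alkene more than a hundred times faster than with a 1,2-disubstituted conjugated diene, so only C3=C4 is converted.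

Step 17
Reactants: 21 (4R)-4-[(tert-butyldimethylsilyl)oxy]-4-{(2S,5R)-5-[(9Z,11Z)-hexadeca-9,11-dien-1-yl]oxolan-2-yl}butan-1-ol
Product: 22 (4R)-4-[(tert-butyldimethylsilyl)oxy]-4-{(2S,5R)-5-[(9Z,11Z)-hexadeca-9,11-dien-1-yl]oxolan-2-yl}butanal
Conditions: Dess–Martin periodinane, CH2Cl2, rt
Reagents that add atoms: none
Why: Dess–Martin oxidation gives the C3 aldehyde under conditions that neither isomerise nor oxidise the Z,Z-diene.

Step 18
Reactants: 22 (4R)-4-[(tert-butyldimethylsilyl)oxy]-4-{(2S,5R)-5-[(9Z,11Z)-hexadeca-9,11-dien-1-yl]oxolan-2-yl}butanal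
Product: 23 methyl (2E,6R)-6-[(tert-butyldimethylsilyl)oxy]-6-{(2S,5R)-5-[(9Z,11Z)-hexadeca-9,11-dien-1-yl]oxolan-2-yl}hex-2-enoate
Conditions: Ph3P=CHCO2Me, CH2Cl2, rt
Reagents that add atoms: methyl (triphenylphosphoranylidene)acetate COC(=O)C=P(c1ccccc1)(c1ccccc1)c1ccccc1
Why: The Wittig reaction of a stabilised ylide adds C1–C2 and gives the (E)-enoate (>20:1) that will serve as the Michael acceptor.

Step 19
Reactants: 23 methyl (2E,6R)-6-[(tert-butyldimethylsilyl)oxy]-6-{(2S,5R)-5-[(9Z,11Z)-hexadeca-9,11-dien-1-yl]oxolan-2-yl}hex-2-enoate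
Product: 24 methyl (2E,6R)-6-hydroxy-6-{(2S,5R)-5-[(9Z,11Z)-hexadeca-9,11-dien-1-yl]oxolan-2-yl}hex-2-enoate
Conditions: HF·pyridine, pyridine, THF, 0 °C → rt
Reagents that add atoms: none
Why: Fluoride desilylation in a weakly acidic medium frees the C6 hydroxyl without generating an alkoxide, so the competing 5-exo oxa-Michael closure onto the enoate does not start.

Step 20
Reactants: 24 methyl (2E,6R)-6-hydroxy-6-{(2S,5R)-5-[(9Z,11Z)-hexadeca-9,11-dien-1-yl]oxolan-2-yl}hex-2-enoate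
Product: 25 methyl (2E,6R)-6-{(2S,5R)-5-[(9Z,11Z)-hexadeca-9,11-dien-1-yl]oxolan-2-yl}-6-[(trifluoromethanesulfonyl)oxy]hex-2-enoate
Conditions: Tf2O, 2,6-lutidine, CH2Cl2, −78 → −40 °C; cold aqueous wash, used at once
Reagents that add atoms: triflic anhydride O=S(=O)(OS(=O)(=O)C(F)(F)F)C(F)(F)F
Why: O-sulfonylation keeps the C6 configuration, the neighbouring ring oxygen retards ionisation of the triflate, and the enoate (unlike an ether or ester oxygen at C3) cannot take part as an internal nucleophile.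

Step 21
Reactants: 26 2,3-dimethylbut-2-ene
Product: 28 2-hydroperoxy-2-methoxypropane, via acetone O-oxide 27 (not isolated)
Conditions: O3, MeOH/CH2Cl2, −78 °C; kept as a solution
Reagents that add atoms: ozone [O-][O+]=O; methanol CO
Why: Ozonolysis by the Criegee mechanism gives a carbonyl oxide that methanol traps as the α-methoxy hydroperoxide, a hydroperoxide masked at one end.

Step 22
Reactants: 25 methyl (2E,6R)-6-{(2S,5R)-5-[(9Z,11Z)-hexadeca-9,11-dien-1-yl]oxolan-2-yl}-6-[(trifluoromethanesulfonyl)oxy]hex-2-enoate; 28 2-hydroperoxy-2-methoxypropane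
Product: 29 methyl (2E,6S)-6-{(2S,5R)-5-[(9Z,11Z)-hexadeca-9,11-dien-1-yl]oxolan-2-yl}-6-[(2-methoxypropan-2-yl)peroxy]hex-2-enoate
Conditions: 28 (2 equiv), KOtBu (1.8 equiv), THF, 0 °C, 10 min; then 25, −20 → 0 °C
Reagents that add atoms: none
Why: SN2 alkylation of the weakly basic, α-effect peroxide anion by the secondary triflate proceeds with inversion, turning (6R) into the (6S), 6,7-syn carbon–oxygen bond of the target, while the β-alkyl enoate is too poor an acceptor to compete at 0 °C.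

Step 23
Reactants: 29 methyl (2E,6S)-6-{(2S,5R)-5-[(9Z,11Z)-hexadeca-9,11-dien-1-yl]oxolan-2-yl}-6-[(2-methoxypropan-2-yl)peroxy]hex-2-enoate
Product: 30 methyl (2E,6S)-6-hydroperoxy-6-{(2S,5R)-5-[(9Z,11Z)-hexadeca-9,11-dien-1-yl]oxolan-2-yl}hex-2-enoate
Conditions: AcOH/THF/H2O (4:2:1), BHT (trace), rt, dark
Reagents that add atoms: none
Why: Mild acid hydrolysis of the peroxyketal cleaves only the ketal carbon–oxygen bonds, so the O–O bond, the C6 centre and the acid-tolerant Z,Z-diene are retained.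

Step 24
Reactants: 30 methyl (2E,6S)-6-hydroperoxy-6-{(2S,5R)-5-[(9Z,11Z)-hexadeca-9,11-dien-1-yl]oxolan-2-yl}hex-2-enoate
Product: 31 methyl 2-[(3S,6S)-6-{(2S,5R)-5-[(9Z,11Z)-hexadeca-9,11-dien-1-yl]oxolan-2-yl}-1,2-dioxan-3-yl]acetate
Conditions: Et2NH (0.3 equiv), CF3CH2OH, rt, until the trans/cis ratio is constant; chromatography, cis isomer resubmitted
Reagents that add atoms: none
Why: Base-catalysed 6-exo-trig intramolecular oxa-Michael (peroxy-Michael) addition closes ring B, and because the addition is reversible the ratio drifts to the diequatorial 3,6-trans dioxane, which sets C3 as (S) relative to the fixed C6.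

Step 25
Reactants: 31 methyl 2-[(3S,6S)-6-{(2S,5R)-5-[(9Z,11Z)-hexadeca-9,11-dien-1-yl]oxolan-2-yl}-1,2-dioxan-3-yl]acetate
Product: 32 stolonic acid B, 2-[(3S,6S)-6-{(2S,5R)-5-[(9Z,11Z)-hexadeca-9,11-dien-1-yl]oxolan-2-yl}-1,2-dioxan-3-yl]acetic acid
Conditions: LiOH (3 equiv), THF/H2O (3:1), 0 °C → rt; then aq HCl (1 mol/L) to pH 3
Reagents that add atoms: lithium hydroxide [Li+].[OH-]
Why: Saponification of the unhindered methyl ester outruns E1cB loss of the β-peroxide, any reversible ring opening re-closes to the same trans isomer, and the carboxylate once formed is inert to elimination, so no stereocentre is disturbed.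

## Compound list
1 | undec-10-en-1-ol | OCCCCCCCCCC=C | starting material
2 | 1-methoxy-4-[(undec-10-en-1-yloxy)methyl]benzene | COc1ccc(COCCCCCCCCCC=C)cc1 | intermediate
3 | rac-2-{9-[(4-methoxybenzyl)oxy]nonyl}oxirane | COc1ccc(COCCCCCCCCCC2CO2)cc1 | intermediate
4 | (2R)-2-{9-[(4-methoxybenzyl)oxy]nonyl}oxirane | COc1ccc(COCCCCCCCCC[C@@H]2CO2)cc1 | intermediate
5 | (5R)-14-[(4-methoxybenzyl)oxy]tetradec-1-en-5-ol | COc1ccc(COCCCCCCCCC[C@@H](O)CCC=C)cc1 | intermediate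
6 | [(2S,5R)-5-{9-[(4-methoxybenzyl)oxy]nonyl}oxolan-2-yl]methanol | COc1ccc(COCCCCCCCCC[C@@H]2CC[C@@H](CO)O2)cc1 | intermediate
7 | (2S,5R)-5-{9-[(4-methoxybenzyl)oxy]nonyl}oxolane-2-carbaldehyde | COc1ccc(COCCCCCCCCC[C@@H]2CC[C@@H](C=O)O2)cc1 | intermediate
8 | (+)-B-allyldiisopinocampheylborane, from (−)-α-pinene | C=CCB([C@H]1C[C@H]2C[C@@H]([C@@H]1C)C2(C)C)[C@H]1C[C@H]2C[C@@H]([C@@H]1C)C2(C)C | starting material
9 | diisopinocampheylborinate ester of 10 | COc1ccc(COCCCCCCCCC[C@@H]2CC[C@@H]([C@H](OB([C@H]3C[C@H]4C[C@@H]([C@@H]3C)C4(C)C)[C@H]3C[C@H]4C[C@@H]([C@@H]3C)C4(C)C)CC=C)O2)cc1 | intermediate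
10 | (1R)-1-[(2S,5R)-5-{9-[(4-methoxybenzyl)oxy]nonyl}oxolan-2-yl]but-3-en-1-ol | COc1ccc(COCCCCCCCCC[C@@H]2CC[C@@H]([C@H](O)CC=C)O2)cc1 | intermediate
11 | TBS ether of 10 | COc1ccc(COCCCCCCCCC[C@@H]2CC[C@@H]([C@H](O[Si](C)(C)C(C)(C)C)CC=C)O2)cc1 | intermediate
12 | 9-[(2R,5S)-5-{(1R)-1-[(tert-butyldimethylsilyl)oxy]but-3-en-1-yl}oxolan-2-yl]nonan-1-ol | OCCCCCCCCC[C@@H]1CC[C@@H]([C@H](O[Si](C)(C)C(C)(C)C)CC=C)O1 | intermediate
13 | 9-[(2R,5S)-5-{(1R)-1-[(tert-butyldimethylsilyl)oxy]but-3-en-1-yl}oxolan-2-yl]nonanal | O=CCCCCCCCC[C@@H]1CC[C@@H]([C@H](O[Si](C)(C)C(C)(C)C)CC=C)O1 | intermediate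
14 | tert-butyl({(1R)-1-[(2S,5R)-5-(dec-9-yn-1-yl)oxolan-2-yl]but-3-en-1-yl}oxy)dimethylsilane | C#CCCCCCCCC[C@@H]1CC[C@@H]([C@H](O[Si](C)(C)C(C)(C)C)CC=C)O1 | intermediate
15 | hex-1-yne | CCCCC#C | starting material
16 | 1-iodohex-1-yne | CCCCC#CI | intermediate
17 | (1Z)-1-iodohex-1-ene | CCCC/C=C\I | intermediate
18 | tert-butyl({(1R)-1-{(2S,5R)-5-[(11Z)-hexadec-11-en-9-yn-1-yl]oxolan-2-yl}but-3-en-1-yl}oxy)dimethylsilane | CCCC/C=C\C#CCCCCCCCC[C@@H]1CC[C@@H]([C@H](O[Si](C)(C)C(C)(C)C)CC=C)O1 | intermediate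
19 | tert-butyl({(1R)-1-{(2S,5R)-5-[(9Z,11Z)-hexadeca-9,11-dien-1-yl]oxolan-2-yl}but-3-en-1-yl}oxy)dimethylsilane | CCCC/C=C\C=C/CCCCCCCC[C@@H]1CC[C@@H]([C@H](O[Si](C)(C)C(C)(C)C)CC=C)O1 | intermediate
20 | B-alkyl-9-BBN adduct of 19 (boron on C3) | CCCC/C=C\C=C/CCCCCCCC[C@@H]1CC[C@@H]([C@H](O[Si](C)(C)C(C)(C)C)CCCB2C3CCCC2CCC3)O1 | intermediate
21 | (4R)-4-[(tert-butyldimethylsilyl)oxy]-4-{(2S,5R)-5-[(9Z,11Z)-hexadeca-9,11-dien-1-yl]oxolan-2-yl}butan-1-ol | CCCC/C=C\C=C/CCCCCCCC[C@@H]1CC[C@@H]([C@H](O[Si](C)(C)C(C)(C)C)CCCO)O1 | intermediate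
22 | (4R)-4-[(tert-butyldimethylsilyl)oxy]-4-{(2S,5R)-5-[(9Z,11Z)-hexadeca-9,11-dien-1-yl]oxolan-2-yl}butanal | CCCC/C=C\C=C/CCCCCCCC[C@@H]1CC[C@@H]([C@H](O[Si](C)(C)C(C)(C)C)CCC=O)O1 | intermediate
23 | methyl (2E,6R)-6-[(tert-butyldimethylsilyl)oxy]-6-{(2S,5R)-5-[(9Z,11Z)-hexadeca-9,11-dien-1-yl]oxolan-2-yl}hex-2-enoate | CCCC/C=C\C=C/CCCCCCCC[C@@H]1CC[C@@H]([C@H](O[Si](C)(C)C(C)(C)C)CC/C=C/C(=O)OC)O1 | intermediate
24 | methyl (2E,6R)-6-hydroxy-6-{(2S,5R)-5-[(9Z,11Z)-hexadeca-9,11-dien-1-yl]oxolan-2-yl}hex-2-enoate | CCCC/C=C\C=C/CCCCCCCC[C@@H]1CC[C@@H]([C@H](O)CC/C=C/C(=O)OC)O1 | intermediate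
25 | methyl (2E,6R)-6-{(2S,5R)-5-[(9Z,11Z)-hexadeca-9,11-dien-1-yl]oxolan-2-yl}-6-[(trifluoromethanesulfonyl)oxy]hex-2-enoate | CCCC/C=C\C=C/CCCCCCCC[C@@H]1CC[C@@H]([C@H](OS(=O)(=O)C(F)(F)F)CC/C=C/C(=O)OC)O1 | intermediate
26 | 2,3-dimethylbut-2-ene | CC(C)=C(C)C | starting material
27 | acetone O-oxide | CC(C)=[O+][O-] | intermediate
28 | 2-hydroperoxy-2-methoxypropane | COC(C)(C)OO | intermediate
29 | methyl (2E,6S)-6-{(2S,5R)-5-[(9Z,11Z)-hexadeca-9,11-dien-1-yl]oxolan-2-yl}-6-[(2-methoxypropan-2-yl)peroxy]hex-2-enoate | CCCC/C=C\C=C/CCCCCCCC[C@@H]1CC[C@@H]([C@@H](OOC(C)(C)OC)CC/C=C/C(=O)OC)O1 | intermediate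
30 | methyl (2E,6S)-6-hydroperoxy-6-{(2S,5R)-5-[(9Z,11Z)-hexadeca-9,11-dien-1-yl]oxolan-2-yl}hex-2-enoate | CCCC/C=C\C=C/CCCCCCCC[C@@H]1CC[C@@H]([C@@H](OO)CC/C=C/C(=O)OC)O1 | intermediate
31 | methyl 2-[(3S,6S)-6-{(2S,5R)-5-[(9Z,11Z)-hexadeca-9,11-dien-1-yl]oxolan-2-yl}-1,2-dioxan-3-yl]acetate | CCCC/C=C\C=C/CCCCCCCC[C@@H]1CC[C@@H]([C@@H]2CC[C@@H](CC(=O)OC)OO2)O1 | intermediate
32 | stolonic acid B | CCCC/C=C\C=C/CCCCCCCC[C@@H]1CC[C@@H]([C@@H]2CC[C@@H](CC(=O)O)OO2)O1 | target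

## Step count and risks
Total step count: 25. Longest linear sequence: 22 (steps 1–11, 14–20 and 22–25, from 1 to 32).

**Step 22 is the most likely to fail.** The peroxide anion must displace a secondary triflate that is flanked by the tetrahydrofuran. Elimination, attack at sulfur and participation of the ring oxygen all compete.

The fallback forms the C6–oxygen bond inside the molecule instead:
- It sets out from aldehyde 22. HC(OMe)3/PPTS/MeOH gives the dimethyl acetal F1.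
- TBAF in THF frees the (6R)-alcohol F2, and MsCl/Et3N gives the mesylate F3.
- Ethereal H2O2 with catalytic TsOH exchanges one methoxy group to give the α-methoxy hydroperoxide F4 (C3 epimers).
- KOtBu/18-crown-6 in THF at 0 °C closes the ring by 6-exo-tet displacement with inversion at C6, giving the 3-methoxy-1,2-dioxane F5.
- TMSOTf in CH2Cl2 at −78 °C generates the peroxycarbenium ion. A Mukaiyama-type addition of 1-(tert-butyldimethylsilyloxy)-1-methoxyethene attaches C1–C2.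
- Equilibration with Et2NH/CF3CH2OH brings the route back at 31.

**Step 24 is second.** The free hydroperoxide may decompose under amine base, or the enoate may equilibrate too slowly to reach a useful trans/cis ratio.

The fallback changes the acceptor and the way the acid is unveiled:
- It sets out from 29. DIBAL in CH2Cl2 at −78 °C (dialkyl peroxides survive it) gives the allylic alcohol F8, and MnO2 gives the enal F9.
- AcOH/THF/H2O unmasks the hydroperoxy enal F10. Its far more reversible peroxy-Michael addition settles on the trans-configured dioxanyl acetaldehyde F11.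
- Pinnick oxidation (NaClO2, NaH2PO4, 2-methylbut-2-ene, tBuOH/H2O) comes back to the route at 32. This path also avoids the saponification.

**Step 15 is third.** The semi-reduction of the enyne may be incomplete or may erode the Z geometry on this lipophilic substrate.

The fallback builds the diene by an sp2–sp2 coupling of two preformed Z alkenes:
- It sets out from aldehyde 13. Stork–Zhao olefination (Ph3P(CH2I) iodide salt, NaHMDS, THF/DMPU, −78 °C) gives the (Z)-vinyl iodide F6.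
- In parallel, 17 is lithiated (tBuLi, Et2O, −78 °C) and quenched with 2-isopropoxy-4,4,5,5-tetramethyl-1,3,2-dioxaborolane to give the (Z)-hexenyl boronate F7.
- Suzuki–Miyaura coupling of the two (Pd(dppf)Cl2, Cs2CO3, THF/H2O, rt) retains both geometries and comes back to the route at 19.

## Further compounds
F1 | step 22 | tert-butyl{[(1R)-1-{(2S,5R)-5-[(9Z,11Z)-hexadeca-9,11-dien-1-yl]oxolan-2-yl}-4,4-dimethoxybutyl]oxy}dimethylsilane | CCCC/C=C\C=C/CCCCCCCC[C@@H]1CC[C@@H]([C@H](O[Si](C)(C)C(C)(C)C)CCC(OC)OC)O1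
F2 | step 22 | (1R)-1-{(2S,5R)-5-[(9Z,11Z)-hexadeca-9,11-dien-1-yl]oxolan-2-yl}-4,4-dimethoxybutan-1-ol | CCCC/C=C\C=C/CCCCCCCC[C@@H]1CC[C@@H]([C@H](O)CCC(OC)OC)O1
F3 | step 22 | (1R)-1-{(2S,5R)-5-[(9Z,11Z)-hexadeca-9,11-dien-1-yl]oxolan-2-yl}-4,4-dimethoxybutyl methanesulfonate | CCCC/C=C\C=C/CCCCCCCC[C@@H]1CC[C@@H]([C@H](OS(C)(=O)=O)CCC(OC)OC)O1
F4 | step 22 | (1R)-4-hydroperoxy-1-{(2S,5R)-5-[(9Z,11Z)-hexadeca-9,11-dien-1-yl]oxolan-2-yl}-4-methoxybutyl methanesulfonate (C4 epimers) | CCCC/C=C\C=C/CCCCCCCC[C@@H]1CC[C@@H]([C@H](OS(C)(=O)=O)CCC(OC)OO)O1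
F5 | step 22 | (6S)-6-{(2S,5R)-5-[(9Z,11Z)-hexadeca-9,11-dien-1-yl]oxolan-2-yl}-3-methoxy-1,2-dioxane (C3 epimers) | CCCC/C=C\C=C/CCCCCCCC[C@@H]1CC[C@@H]([C@@H]2CCC(OC)OO2)O1
F6 | step 15 | tert-butyl({(1R)-1-{(2S,5R)-5-[(9Z)-10-iododec-9-en-1-yl]oxolan-2-yl}but-3-en-1-yl}oxy)dimethylsilane | I/C=C\CCCCCCCC[C@@H]1CC[C@@H]([C@H](O[Si](C)(C)C(C)(C)C)CC=C)O1
F7 | step 15 | 2-[(1Z)-hex-1-en-1-yl]-4,4,5,5-tetramethyl-1,3,2-dioxaborolane | CCCC/C=C\B1OC(C)(C)C(C)(C)O1
F8 | step 24 | (2E,6S)-6-{(2S,5R)-5-[(9Z,11Z)-hexadeca-9,11-dien-1-yl]oxolan-2-yl}-6-[(2-methoxypropan-2-yl)peroxy]hex-2-en-1-ol | CCCC/C=C\C=C/CCCCCCCC[C@@H]1CC[C@@H]([C@@H](OOC(C)(C)OC)CC/C=C/CO)O1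
F9 | step 24 | (2E,6S)-6-{(2S,5R)-5-[(9Z,11Z)-hexadeca-9,11-dien-1-yl]oxolan-2-yl}-6-[(2-methoxypropan-2-yl)peroxy]hex-2-enal | CCCC/C=C\C=C/CCCCCCCC[C@@H]1CC[C@@H]([C@@H](OOC(C)(C)OC)CC/C=C/C=O)O1
F10 | step 24 | (2E,6S)-6-hydroperoxy-6-{(2S,5R)-5-[(9Z,11Z)-hexadeca-9,11-dien-1-yl]oxolan-2-yl}hex-2-enal | CCCC/C=C\C=C/CCCCCCCC[C@@H]1CC[C@@H]([C@@H](OO)CC/C=C/C=O)O1
F11 | step 24 | 2-[(3S,6S)-6-{(2S,5R)-5-[(9Z,11Z)-hexadeca-9,11-dien-1-yl]oxolan-2-yl}-1,2-dioxan-3-yl]acetaldehyde | CCCC/C=C\C=C/CCCCCCCC[C@@H]1CC[C@@H]([C@@H]2CC[C@@H](CC=O)OO2)O1
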